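## Retrosynthetic overview

- **Feature:** N1' of the N-linked indole (ring B, primed locants) is bonded to C2', C7a' and C4 of the methoxyindole (ring A), and the ring B bromine at C5' sits next to C4'. Ring B can therefore be built on an amino group already at C4, as a 4'-oxo-4',5',6',7'-tetrahydroindole, and the crowded C4–N1' bond never has to be made by N-arylation of an indole.
- **Late stage:** the C3 and C3' bromines are removed first (innate indole C3 reactivity), then the tosyl group. The 5'-bromoindole traces back through a dihydroindole, a bromohydrin and an α-bromoketone to the 4'-ketone, whose only α-carbon is C5'.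
- **Key disconnection:** N1'–C2' and N1'–C7a'. The pyrrole of ring B comes from 4-amino-5-bromo-7-methoxy-1-tosylindole and 6,7-dihydro-1-benzofuran-4(5H)-one by oxygen-to-nitrogen exchange.
- **Aniline partner:** it is made from 4-bromo-7-methoxy-1H-indole by tosylation, C–N coupling with an ammonia surrogate, hydrolysis and bromination at C5.
- **Ring order:** ring A is bought intact, the pyrrole of ring B closes in step 5, and the carbocycle of ring B (bought as a cyclohexanone) is aromatised in step 9.

Key step: step 5

Assumption: the target SMILES carries no descriptor for the hindered C4–N1' axis, so the route aims at the racemate. The sp3 centres in 9, 11 and 12 are transient and are drawn without descriptors.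

## Route

Step 1
Reactants: 1 4-bromo-7-methoxy-1H-indole
Product: 3 4-bromo-7-methoxy-1-tosyl-1H-indole, via sodium indolide 2 (not isolated)
Conditions: NaH, DMF, 0 °C; then TsCl, 0 °C → rt
Reagents that add atoms: p-toluenesulfonyl chloride (TsCl), Cc1ccc(S(=O)(=O)Cl)cc1
Why: N-sulfonylation of the indolide anion, which lowers the nucleophilicity of N1 and C3 of ring A for the coupling, bromination and acid steps that follow.

Step 2
Reactants: 3 4-bromo-7-methoxy-1-tosyl-1H-indole
Product: 4 N-(diphenylmethylidene)-7-methoxy-1-tosyl-1H-indol-4-amine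
Conditions: Ph2C=NH, Pd2(dba)3 (cat.), rac-BINAP (cat.), Cs2CO3, toluene, 100 °C
Reagents that add atoms: benzophenone imine, N=C(c1ccccc1)c1ccccc1
Why: Buchwald–Hartwig amination with benzophenone imine as ammonia surrogate, in which zerovalent palladium inserts into the only C–Br bond and the mild base Cs2CO3 spares the sulfonamide.

Step 3
Reactants: 4 N-(diphenylmethylidene)-7-methoxy-1-tosyl-1H-indol-4-amine
Product: 5 4-amino-7-methoxy-1-tosyl-1H-indole
Conditions: 2 M aq. HCl, THF, rt; then aq. NaOH to pH 8
Reagents that add atoms: none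
Why: Acid hydrolysis of an N-aryl ketimine, which is fast at room temperature and should leave the sulfonamide and the methyl ether untouched.

Step 4
Reactants: 5 4-amino-7-methoxy-1-tosyl-1H-indole
Product: 6 4-amino-5-bromo-7-methoxy-1-tosyl-1H-indole
Conditions: NBS (1.0 equiv), DMF, −20 → 0 °C, dark
Reagents that add atoms: N-bromosuccinimide (NBS), O=C1CCC(=O)N1Br
Why: Electrophilic aromatic bromination steered by the strongest donor, since the amino group activates C5 (ortho, and para to N1), its para position C7 is blocked by methoxy, its other ortho position is the ring fusion C3a, and C3 is deactivated by the tosyl group.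

Step 5
Reactants: 6 4-amino-5-bromo-7-methoxy-1-tosyl-1H-indole; 7 6,7-dihydro-1-benzofuran-4(5H)-one
Product: 10 1-(5-bromo-7-methoxy-1-tosyl-1H-indol-4-yl)-6,7-dihydro-1H-indol-4(5H)-one, via enaminone aldehyde 8 (not isolated), via cyclic hemiaminal 9 (not isolated)
Conditions: 7 (3 equiv), p-TsOH·H2O (0.3 equiv), xylenes, 140 °C, Dean–Stark
Reagents that add atoms: none
Why: Protonation of the C4' carbonyl of 7 makes C7a', the β-carbon of the vinylogous ester, electrophilic enough to take up the aniline nitrogen of 6 in a conjugate addition, and collapse of the resulting N,O-ketal breaks the C7a'–O bond and, after tautomerisation of the released enol, leaves enaminone aldehyde 8. The same nitrogen then adds to the aldehyde carbon C2' in a 5-exo-trig closure to hemiaminal 9, and loss of water gives the aromatic pyrrole of ring B, so N1'–C7a' and N1'–C2' are both made in one flask. The closest known reaction type is the conversion of 4-oxotetrahydrobenzofurans into 1-substituted 4-oxotetrahydroindoles by primary amines, a Paal–Knorr-type exchange of the ring heteroatom. No stereocentre remains in 10, because the carbinol centre C2' of 9 is lost on dehydration and the C4–N1' bond becomes a hindered axis without control, hence racemic. The selectivity required is attack at C7a' in preference to C4', and it is secured because any ketimine formed at the weakly electrophilic C4' can revert, whereas the C7a' path drains irreversibly into an aromatic pyrrole that is also a better stabilised vinylogous amide. The ortho bromine and the peri C3–H slow the first addition, so excess 7, a high-boiling non-nucleophilic solvent and azeotropic removal of water are used, conditions that the sulfonamide, aryl bromide and methyl ether should tolerate.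

Step 6
Reactants: 10 1-(5-bromo-7-methoxy-1-tosyl-1H-indol-4-yl)-6,7-dihydro-1H-indol-4(5H)-one
Product: 11 5-bromo-1-(5-bromo-7-methoxy-1-tosyl-1H-indol-4-yl)-6,7-dihydro-1H-indol-4(5H)-one
Conditions: CuBr2 (2.1 equiv), EtOAc/CHCl3 (1:1), reflux
Reagents that add atoms: CuBr2 (cupric bromide), [Cu+2].[Br-].[Br-]
Why: α-Bromination of a ketone through its copper-bound enol, which can only occur at C5' because C3a' carries no hydrogen, should outrun attack on the acyl-deactivated pyrrole and the tosyl-deactivated ring A, and sets C5' without control as a centre that step 8 erases.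

Step 7
Reactants: 11 5-bromo-1-(5-bromo-7-methoxy-1-tosyl-1H-indol-4-yl)-6,7-dihydro-1H-indol-4(5H)-one
Product: 12 5-bromo-1-(5-bromo-7-methoxy-1-tosyl-1H-indol-4-yl)-4,5,6,7-tetrahydro-1H-indol-4-ol
Conditions: NaBH4, MeOH/THF, 0 °C
Reagents that add atoms: none
Why: Borohydride 1,2-reduction of an α-bromoketone, in which the bromine raises the electrophilicity of the otherwise sluggish vinylogous amide carbonyl, and the cis/trans mixture at C4'/C5' does not matter because both carbons become sp2 in step 8.

Step 8
Reactants: 12 5-bromo-1-(5-bromo-7-methoxy-1-tosyl-1H-indol-4-yl)-4,5,6,7-tetrahydro-1H-indol-4-ol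
Product: 13 5-bromo-4-(5-bromo-6,7-dihydro-1H-indol-1-yl)-7-methoxy-1-tosyl-1H-indole
Conditions: p-TsOH·H2O (cat.), toluene, 60 °C
Reagents that add atoms: none
Why: Acid-catalysed E1 dehydration, in which ionisation at C4' gives a pyrrole-stabilised (azafulvenium-type) cation whose only β-hydrogen is on C5', so the C4'=C5'(Br) alkene is the single possible regioisomer.

Step 9
Reactants: 13 5-bromo-4-(5-bromo-6,7-dihydro-1H-indol-1-yl)-7-methoxy-1-tosyl-1H-indole
Product: 14 5-bromo-4-(5-bromo-1H-indol-1-yl)-7-methoxy-1-tosyl-1H-indole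
Conditions: DDQ (1.2 equiv), 1,4-dioxane, rt → 60 °C
Reagents that add atoms: none
Why: Dehydrogenative aromatisation with DDQ, by hydride abstraction from C7' next to the pyrrole carbon C7a' and loss of a proton from C6', which should deliver the benzene ring of ring B with the vinylic C5'–Br bond intact.

Step 10
Reactants: 14 5-bromo-4-(5-bromo-1H-indol-1-yl)-7-methoxy-1-tosyl-1H-indole
Product: 15 5-bromo-4-(5-bromo-1H-indol-1-yl)-7-methoxy-1H-indole
Conditions: KOH, MeOH/THF, 60 °C; then 1 M aq. HCl to pH 7
Reagents that add atoms: none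
Why: Basic hydrolysis of an N-sulfonylindole, where hydroxide attacks sulfur and expels the indolide, a departure helped by the strain between the tosyl group and the 7-methoxy group, while the aryl bromides are inert.

Step 11
Reactants: 15 5-bromo-4-(5-bromo-1H-indol-1-yl)-7-methoxy-1H-indole
Product: 17 rivularin B [3,5-dibromo-4-(3,5-dibromo-1H-indol-1-yl)-7-methoxy-1H-indole], via 3'-monobromide 16 (not isolated)
Conditions: NBS (2.05 equiv), DMF, −20 → 0 °C, dark
Reagents that add atoms: N-bromosuccinimide (NBS), O=C1CCC(=O)N1Br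
Why: Electrophilic substitution at C3, the most nucleophilic carbon of an indole, should occur on both rings, first at the open C3' to give 16 and then at the peri-flanked C3, while C2, C2' and C6 are less activated and no stereocentre is created.

## Compound list

1 | 4-bromo-7-methoxy-1H-indole | COc1ccc(Br)c2cc[nH]c12 | starting material
2 | sodium 4-bromo-7-methoxyindol-1-ide | COc1ccc(Br)c2cc[n-]c12.[Na+] | intermediate
3 | 4-bromo-7-methoxy-1-tosyl-1H-indole | COc1ccc(Br)c2ccn(S(=O)(=O)c3ccc(C)cc3)c12 | intermediate
4 | N-(diphenylmethylidene)-7-methoxy-1-tosyl-1H-indol-4-amine | COc1ccc(N=C(c3ccccc3)c4ccccc4)c2ccn(S(=O)(=O)c5ccc(C)cc5)c12 | intermediate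
5 | 4-amino-7-methoxy-1-tosyl-1H-indole | COc1ccc(N)c2ccn(S(=O)(=O)c3ccc(C)cc3)c12 | intermediate
6 | 4-amino-5-bromo-7-methoxy-1-tosyl-1H-indole | COc1cc(Br)c(N)c2ccn(S(=O)(=O)c3ccc(C)cc3)c12 | intermediate
7 | 6,7-dihydro-1-benzofuran-4(5H)-one | O=C1CCCc2occc21 | starting material
8 | 2-{2-[(5-bromo-7-methoxy-1-tosyl-1H-indol-4-yl)amino]-6-oxocyclohex-1-en-1-yl}acetaldehyde | COc1cc(Br)c(NC3=C(CC=O)C(=O)CCC3)c2ccn(S(=O)(=O)c4ccc(C)cc4)c12 | intermediate
9 | 1-(5-bromo-7-methoxy-1-tosyl-1H-indol-4-yl)-2-hydroxy-2,3,6,7-tetrahydro-1H-indol-4(5H)-one (C2' unspecified) | COc1cc(Br)c(N3C(O)CC4=C3CCCC4=O)c2ccn(S(=O)(=O)c5ccc(C)cc5)c12 | intermediate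
10 | 1-(5-bromo-7-methoxy-1-tosyl-1H-indol-4-yl)-6,7-dihydro-1H-indol-4(5H)-one | COc1cc(Br)c(-n3ccc4c3CCCC4=O)c2ccn(S(=O)(=O)c5ccc(C)cc5)c12 | intermediate
11 | 5-bromo-1-(5-bromo-7-methoxy-1-tosyl-1H-indol-4-yl)-6,7-dihydro-1H-indol-4(5H)-one (stereoisomer mixture) | COc1cc(Br)c(-n3ccc4c3CCC(Br)C4=O)c2ccn(S(=O)(=O)c5ccc(C)cc5)c12 | intermediate
12 | 5-bromo-1-(5-bromo-7-methoxy-1-tosyl-1H-indol-4-yl)-4,5,6,7-tetrahydro-1H-indol-4-ol (stereoisomer mixture) | COc1cc(Br)c(-n3ccc4c3CCC(Br)C4O)c2ccn(S(=O)(=O)c5ccc(C)cc5)c12 | intermediate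
13 | 5-bromo-4-(5-bromo-6,7-dihydro-1H-indol-1-yl)-7-methoxy-1-tosyl-1H-indole | COc1cc(Br)c(-n3ccc4c3CCC(Br)=C4)c2ccn(S(=O)(=O)c5ccc(C)cc5)c12 | intermediate
14 | 5-bromo-4-(5-bromo-1H-indol-1-yl)-7-methoxy-1-tosyl-1H-indole | COc1cc(Br)c(-n3ccc4cc(Br)ccc43)c2ccn(S(=O)(=O)c5ccc(C)cc5)c12 | intermediate
15 | 5-bromo-4-(5-bromo-1H-indol-1-yl)-7-methoxy-1H-indole | COc1cc(Br)c(-n3ccc4cc(Br)ccc43)c2cc[nH]c12 | intermediate
16 | 5-bromo-4-(3,5-dibromo-1H-indol-1-yl)-7-methoxy-1H-indole | COc1cc(Br)c(-n3cc(Br)c4cc(Br)ccc43)c2cc[nH]c12 | intermediate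
17 | rivularin B, 3,5-dibromo-4-(3,5-dibromo-1H-indol-1-yl)-7-methoxy-1H-indole | COc1cc(Br)c(-n2cc(Br)c3cc(Br)ccc32)c2c(Br)c[nH]c12 | target

## Step count

Total step count: 11.
Longest linear sequence: 11 steps (1 to 17). Compound 7 enters as purchased.

## Steps most likely to fail

**Step 5.**
- **Risk:** the hindered and weakly nucleophilic aniline may add to C7a' too slowly. The aromatic furan would then stay unopened, or the furanone would be consumed by self-condensation before the exchange takes place.
- **Fallback:** it sets out from 6 and forms the N1'–C7a' bond on a non-aromatic partner. Compound 6 is condensed with purchased 2-allylcyclohexane-1,3-dione (C=CCC1C(=O)CCCC1=O) under p-TsOH in toluene with a Dean–Stark trap. This gives 2-allyl-3-[(5-bromo-7-methoxy-1-tosyl-1H-indol-4-yl)amino]cyclohex-2-en-1-one F1.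
- **Return to the route:** Lemieux–Johnson cleavage of the terminal alkene (OsO4 cat., NaIO4, 2,6-lutidine, dioxane/H2O) unmasks the aldehyde. The fallback rejoins the route at 8, which closes through 9 to 10 on brief warming with catalytic acid.

**Step 6.**
- **Risk:** electrophilic bromination of the pyrrole at C2', or a second bromination at C5', may compete with monobromination of the enol.
- **Fallback:** it sets out from 10 and fixes the enol as a discrete derivative before any bromine source is present. Soft enolisation (TMSOTf, Et3N, CH2Cl2, 0 °C) gives 1-(5-bromo-7-methoxy-1-tosyl-1H-indol-4-yl)-4-(trimethylsilyloxy)-6,7-dihydro-1H-indole F2.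
- **Return to the route:** one equivalent of NBS in THF at −78 °C brominates the enol ether carbon C5', and the fallback rejoins the route at 11.

**Step 11.**
- **Risk:** the two indoles may consume NBS unevenly. That would bring over-bromination at C2, C2' or C6 while the peri-hindered C3 remains partly unreacted.
- **Fallback:** it sets out from 14 and brominates the rings one at a time. With ring A still deactivated by the tosyl group, one equivalent of NBS in DMF should attack only C3' and give 5-bromo-4-(3,5-dibromo-1H-indol-1-yl)-7-methoxy-1-tosyl-1H-indole F3.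
- **Return to the route:** hydrolysis with KOH in MeOH/THF rejoins the route at 16, now isolated. One equivalent of pyridinium tribromide in THF at 0 °C then brominates C3 to give 17.

## Further compounds

F1 | step 5 | 2-allyl-3-[(5-bromo-7-methoxy-1-tosyl-1H-indol-4-yl)amino]cyclohex-2-en-1-one | COc1cc(Br)c(NC3=C(CC=C)C(=O)CCC3)c2ccn(S(=O)(=O)c4ccc(C)cc4)c12
F2 | step 6 | 1-(5-bromo-7-methoxy-1-tosyl-1H-indol-4-yl)-4-(trimethylsilyloxy)-6,7-dihydro-1H-indole | COc1cc(Br)c(-n3ccc4c3CCC=C4O[Si](C)(C)C)c2ccn(S(=O)(=O)c5ccc(C)cc5)c12
F3 | step 11 | 5-bromo-4-(3,5-dibromo-1H-indol-1-yl)-7-methoxy-1-tosyl-1H-indole | COc1cc(Br)c(-n3cc(Br)c4cc(Br)ccc43)c2ccn(S(=O)(=O)c5ccc(C)cc5)c12
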